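**Retrosynthetic overview**

1. Ring numbering: C1 (C=O), C2=C3, C4 (CH2), C5 (C–OH bearing nonadecyl), C6 (CH2). The plan rests on C3 being β to the C1 carbonyl while C4 is a methylene attached to the tertiary carbinol C5.
2. C2=C3 is made last by E1cB loss of benzenesulfinate from C3 of a β-sulfonyl ketone; the C1 carbonyl is carried until then as a 1,3-dithiane.
3. The only ring is closed at C3–C4: an α-sulfonyl carbanion at C3 opens a 2,2-disubstituted C5/C4 epoxide at its CH2 (6-endo).
4. The open-chain epoxy sulfone comes from a dithiane linchpin: C1–C6 by opening silyl-protected (S)-2-nonadecylglycidol with a lithiated 2-(2-silyloxyethyl)dithiane, then arm → sulfone and diol → epoxide.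
5. C5 is set by Sharpless epoxidation of 2-methylidenehenicosan-1-ol, made from octadecylmagnesium bromide and methyl 2-(bromomethyl)acrylate followed by iBu2AlH.

Key step: step 12

Assumption: the sulfonyl-bearing carbon formed in step 12 is a transient stereocentre; 22 and 23 are drawn as the epimer with the sulfonyl group trans to the hydroxyl, and the other epimer, should it form, would converge on 24 in step 14.

**Route**

Step 1
Reactants: 1 1-bromooctadecane; 2 methyl 2-(bromomethyl)prop-2-enoate
Product: 4 methyl 2-methylidenehenicosanoate, via octadecylmagnesium bromide 3 (not isolated)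
Conditions: Mg, THF, reflux; then 2, CuI (10 mol %), THF, −78 → 0 °C
Reagents that add atoms: none
Why: Copper-catalysed allylic substitution (SN2′) of a primary Grignard reagent on a 2-(bromomethyl)acrylate is much faster than ester addition at low temperature and regenerates the 1,1-disubstituted acrylate, now carrying the C19 chain.

Step 2
Reactants: 4 methyl 2-methylidenehenicosanoate
Product: 5 2-methylidenehenicosan-1-ol
Conditions: iBu2AlH (2.5 equiv), CH2Cl2, −78 → 0 °C
Reagents that add atoms: none
Why: iBu2AlH reduction of an α-substituted acrylate ester proceeds by clean 1,2-hydride delivery to give the allylic alcohol without conjugate reduction.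

Step 3
Reactants: 5 2-methylidenehenicosan-1-ol
Product: 6 [(2S)-2-nonadecyloxiran-2-yl]methanol
Conditions: Ti(OiPr)4 (10 mol %), L-(+)-diethyl tartrate (12 mol %), t-BuOOH, 4 Å MS, CH2Cl2, −20 °C
Reagents that add atoms: tert-butyl hydroperoxide, CC(C)(C)OO
Why: In the Sharpless asymmetric epoxidation the allylic hydroxyl binds the titanium tartrate catalyst, and the L-(+)-tartrate directs oxygen to the alkene face that gives the (S)-epoxy alcohol, as with other 2-alkylallyl alcohols; this sets C5, the only permanent stereocentre.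

Step 4
Reactants: 6 [(2S)-2-nonadecyloxiran-2-yl]methanol
Product: 7 tert-butyl{[(2R)-2-nonadecyloxiran-2-yl]methoxy}diphenylsilane
Conditions: TBDPSCl, imidazole, CH2Cl2, 0 °C → rt
Reagents that add atoms: tert-butyl(chloro)diphenylsilane, CC(C)(C)[Si](Cl)(c1ccccc1)c1ccccc1
Why: Imidazole-promoted silylation of the primary alcohol masks the hydroxyl for the organolithium step and leaves the epoxide CH2 as the only electrophilic carbon; the descriptor changes from S to R by CIP priority only.

Step 5
Reactants: 8 1,3-dithiane; 9 (2-bromoethoxy)(tert-butyl)dimethylsilane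
Product: 11 tert-butyl[2-(1,3-dithian-2-yl)ethoxy]dimethylsilane, via 2-lithio-1,3-dithiane 10 (not isolated)
Conditions: n-BuLi, THF, −30 °C; then 9, −78 °C → rt
Reagents that add atoms: none
Why: Corey–Seebach alkylation of 2-lithio-1,3-dithiane with a primary bromide installs the future C2–C3 arm with its oxygen already protected.

Step 6
Reactants: 11 tert-butyl[2-(1,3-dithian-2-yl)ethoxy]dimethylsilane; 7 tert-butyl{[(2R)-2-nonadecyloxiran-2-yl]methoxy}diphenylsilane
Product: 13 (2R)-1-[(tert-butyldiphenylsilyl)oxy]-2-[(2-{2-[(tert-butyldimethylsilyl)oxy]ethyl}-1,3-dithian-2-yl)methyl]henicosan-2-ol, via the lithiated dithiane 12 (not isolated)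
Conditions: t-BuLi, THF/HMPA (10:1), −78 °C; then 7, −78 → 0 °C
Reagents that add atoms: none
Why: In this Corey–Seebach epoxide opening the dithianyl anion (future C1) attacks the unsubstituted epoxide carbon (future C6) by SN2, the only accessible site of a 2,2-disubstituted oxirane, so the C5–O bond and its configuration stay untouched.

Step 7
Reactants: 13 the bis-silyl ether carbinol
Product: 14 (2R)-1-[(tert-butyldiphenylsilyl)oxy]-2-{[2-(2-hydroxyethyl)-1,3-dithian-2-yl]methyl}henicosan-2-ol
Conditions: CSA (10 mol %), MeOH/CH2Cl2 (1:1), 0 °C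
Reagents that add atoms: none
Why: Acid-catalysed methanolysis cleaves a primary tert-butyldimethylsilyl ether far faster than the more acid-stable tert-butyldiphenylsilyl ether (selective desilylation), and neither the dithiane nor the tertiary alcohol reacts under these conditions.

Step 8
Reactants: 14 the arm alcohol
Product: 15 (2R)-1-[(tert-butyldiphenylsilyl)oxy]-2-{[2-(2-iodoethyl)-1,3-dithian-2-yl]methyl}henicosan-2-ol
Conditions: PPh3, I2, imidazole, CH2Cl2, 0 °C → rt
Reagents that add atoms: iodine, II
Why: Appel-type iodination (Garegg–Samuelsson conditions) converts only the unhindered primary alcohol through its alkoxyphosphonium salt, since the tertiary hydroxyl cannot undergo SN2 displacement.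

Step 9
Reactants: 15 the arm iodide; 16 sodium benzenesulfinate
Product: 17 (2R)-1-[(tert-butyldiphenylsilyl)oxy]-2-({2-[2-(phenylsulfonyl)ethyl]-1,3-dithian-2-yl}methyl)henicosan-2-ol
Conditions: DMF, rt → 40 °C
Reagents that add atoms: none
Why: S-alkylation of the sulfinate anion by the primary iodide (SN2) in a dipolar aprotic solvent gives the sulfone, and the weakly basic sulfinate leaves the neutral tertiary alcohol alone.

Step 10
Reactants: 17 the silyl ether sulfone
Product: 18 (2R)-2-({2-[2-(phenylsulfonyl)ethyl]-1,3-dithian-2-yl}methyl)henicosane-1,2-diol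
Conditions: Bu4NF, THF, 0 °C → rt
Reagents that add atoms: none
Why: Fluoride-mediated desilylation removes the tert-butyldiphenylsilyl group and frees the 1,2-diol, with no electrophile present for the reversibly formed sulfonyl anion.

Step 11
Reactants: 18 the sulfonyl diol
Product: 20 2-{[(2R)-2-nonadecyloxiran-2-yl]methyl}-2-[2-(phenylsulfonyl)ethyl]-1,3-dithiane, via the hydroxy tosylate 19 (not isolated)
Conditions: TsCl, Et3N, Bu2SnO (5 mol %), CH2Cl2, rt; then K2CO3, MeOH, 0 °C → rt
Reagents that add atoms: none
Why: Tin-catalysed selective tosylation of the primary hydroxyl of the 1,2-diol, then intramolecular Williamson closure (3-exo-tet) by the tertiary alkoxide, rebuilds the epoxide on the C4 side without ever breaking the C5–O bond, so the configuration is retained.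

Step 12
Reactants: 20 the epoxy sulfone
Product: 22 (8S,10S)-8-nonadecyl-10-(phenylsulfonyl)-1,5-dithiaspiro[5.5]undecan-8-ol, via the α-lithio sulfone 21 (not isolated)
Conditions: n-BuLi (1.1 equiv), THF, −78 °C → rt; then H2O
Reagents that add atoms: none
Why: n-BuLi removes a proton α to the sulfone, the only acidic C–H in 20, and the resulting carbanion C3 attacks the epoxide CH2 (C4) from the rear of the C4–O bond in an intramolecular SN2 reaction, forming C3–C4 and releasing the C5 lithium alkoxide. The closest known reaction type is the cyclisation of epoxy sulfones and epoxy nitriles through their stabilised carbanions. The carbocycle C1–C6 closes in the 6-endo-tet mode, because the 5-exo alternative would need substitution at the fully substituted C5. The C5–O bond is not broken, so the carbinol configuration from step 3 is carried over; the new centre at the sulfonyl carbon is not controlled by design (the equatorial sulfone, trans to the hydroxyl, is expected) and is erased in step 14. The step needs attack at C4 rather than C5 and carbanion formation at C3 only: the first is secured by the primary versus quaternary substitution of the two epoxide carbons, the second by the dithiane, which masks the C1 carbonyl so that no enolisable or eliminable position competes.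

Step 13
Reactants: 22 the spirocyclic hydroxy sulfone
Product: 23 (3R,5S)-3-hydroxy-3-nonadecyl-5-(phenylsulfonyl)cyclohexan-1-one
Conditions: MeI, CaCO3, MeCN/H2O (4:1), 45 °C
Reagents that add atoms: water, O
Why: Alkylative thioketal hydrolysis (S-methylation, ring opening to the thionium ion, capture by water) unveils the C1 ketone under conditions buffered by CaCO3, to which the sulfone and the tertiary alcohol are inert.

Step 14
Reactants: 23 the β-sulfonyl ketone
Product: 24 (5S)-5-hydroxy-5-nonadecylcyclohex-2-en-1-one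
Conditions: Et3N, CH2Cl2, 0 °C → rt
Reagents that add atoms: none
Why: E1cB elimination through the C2 enolate expels benzenesulfinate from C3, a far better leaving group than the C5 hydroxyl, so the C2=C3 enone forms regiospecifically with the tertiary alcohol and its configuration intact.

**Compound list**

1 | 1-bromooctadecane | CCCCCCCCCCCCCCCCCCBr | starting material
2 | methyl 2-(bromomethyl)prop-2-enoate | C=C(CBr)C(=O)OC | starting material
3 | octadecylmagnesium bromide | CCCCCCCCCCCCCCCCCC[Mg]Br | intermediate (not isolated)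
4 | methyl 2-methylidenehenicosanoate | CCCCCCCCCCCCCCCCCCCC(=C)C(=O)OC | intermediate
5 | 2-methylidenehenicosan-1-ol | CCCCCCCCCCCCCCCCCCCC(=C)CO | intermediate
6 | [(2S)-2-nonadecyloxiran-2-yl]methanol | CCCCCCCCCCCCCCCCCCC[C@]1(CO)CO1 | intermediate
7 | tert-butyl{[(2R)-2-nonadecyloxiran-2-yl]methoxy}diphenylsilane | CCCCCCCCCCCCCCCCCCC[C@]1(CO[Si](c2ccccc2)(c2ccccc2)C(C)(C)C)CO1 | intermediate
8 | 1,3-dithiane | C1CSCSC1 | starting material
9 | (2-bromoethoxy)(tert-butyl)dimethylsilane | BrCCO[Si](C)(C)C(C)(C)C | starting material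
10 | 2-lithio-1,3-dithiane | [Li]C1SCCCS1 | intermediate (not isolated)
11 | tert-butyl[2-(1,3-dithian-2-yl)ethoxy]dimethylsilane | CC(C)(C)[Si](C)(C)OCCC1SCCCS1 | intermediate
12 | (2-{2-[(tert-butyldimethylsilyl)oxy]ethyl}-1,3-dithian-2-yl)lithium | [Li]C1(CCO[Si](C)(C)C(C)(C)C)SCCCS1 | intermediate (not isolated)
13 | (2R)-1-[(tert-butyldiphenylsilyl)oxy]-2-[(2-{2-[(tert-butyldimethylsilyl)oxy]ethyl}-1,3-dithian-2-yl)methyl]henicosan-2-ol | CCCCCCCCCCCCCCCCCCC[C@](O)(CO[Si](c1ccccc1)(c1ccccc1)C(C)(C)C)CC1(CCO[Si](C)(C)C(C)(C)C)SCCCS1 | intermediate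
14 | (2R)-1-[(tert-butyldiphenylsilyl)oxy]-2-{[2-(2-hydroxyethyl)-1,3-dithian-2-yl]methyl}henicosan-2-ol | CCCCCCCCCCCCCCCCCCC[C@](O)(CO[Si](c1ccccc1)(c1ccccc1)C(C)(C)C)CC1(CCO)SCCCS1 | intermediate
15 | (2R)-1-[(tert-butyldiphenylsilyl)oxy]-2-{[2-(2-iodoethyl)-1,3-dithian-2-yl]methyl}henicosan-2-ol | CCCCCCCCCCCCCCCCCCC[C@](O)(CO[Si](c1ccccc1)(c1ccccc1)C(C)(C)C)CC1(CCI)SCCCS1 | intermediate
16 | sodium benzenesulfinate | [Na+].[O-]S(=O)c1ccccc1 | starting material
17 | (2R)-1-[(tert-butyldiphenylsilyl)oxy]-2-({2-[2-(phenylsulfonyl)ethyl]-1,3-dithian-2-yl}methyl)henicosan-2-ol | CCCCCCCCCCCCCCCCCCC[C@](O)(CO[Si](c1ccccc1)(c1ccccc1)C(C)(C)C)CC1(CCS(=O)(=O)c2ccccc2)SCCCS1 | intermediate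
18 | (2R)-2-({2-[2-(phenylsulfonyl)ethyl]-1,3-dithian-2-yl}methyl)henicosane-1,2-diol | CCCCCCCCCCCCCCCCCCC[C@](O)(CO)CC1(CCS(=O)(=O)c2ccccc2)SCCCS1 | intermediate
19 | (2R)-2-hydroxy-2-({2-[2-(phenylsulfonyl)ethyl]-1,3-dithian-2-yl}methyl)henicosyl 4-methylbenzenesulfonate | CCCCCCCCCCCCCCCCCCC[C@](O)(COS(=O)(=O)c1ccc(C)cc1)CC1(CCS(=O)(=O)c2ccccc2)SCCCS1 | intermediate (not isolated)
20 | 2-{[(2R)-2-nonadecyloxiran-2-yl]methyl}-2-[2-(phenylsulfonyl)ethyl]-1,3-dithiane | CCCCCCCCCCCCCCCCCCC[C@]1(CO1)CC1(CCS(=O)(=O)c2ccccc2)SCCCS1 | intermediate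
21 | [2-(2-{[(2R)-2-nonadecyloxiran-2-yl]methyl}-1,3-dithian-2-yl)-1-(phenylsulfonyl)ethyl]lithium | CCCCCCCCCCCCCCCCCCC[C@]1(CO1)CC1(CC([Li])S(=O)(=O)c2ccccc2)SCCCS1 | intermediate (not isolated)
22 | (8S,10S)-8-nonadecyl-10-(phenylsulfonyl)-1,5-dithiaspiro[5.5]undecan-8-ol | CCCCCCCCCCCCCCCCCCC[C@]1(O)C[C@H](S(=O)(=O)c2ccccc2)CC2(C1)SCCCS2 | intermediate
23 | (3R,5S)-3-hydroxy-3-nonadecyl-5-(phenylsulfonyl)cyclohexan-1-one | CCCCCCCCCCCCCCCCCCC[C@]1(O)C[C@H](S(=O)(=O)c2ccccc2)CC(=O)C1 | intermediate
24 | (5S)-5-hydroxy-5-nonadecylcyclohex-2-en-1-one | CCCCCCCCCCCCCCCCCCC[C@]1(O)CC=CC(=O)C1 | target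

**Step count**

Total: 14 steps. Longest linear sequence: 13 steps (steps 1–4 and 6–14; step 5 is the side branch).

**Steps most likely to fail**

Step 12. The 6-endo attack at a CH2 next to a fully substituted carbon may be slow. The carbanion could then be lost to proton transfer, or the epoxide could isomerise under base to an allylic alkoxide, instead of the ring closing. The fallback replaces the epoxide opening by a 6-exo-tet sulfonate displacement. It sets out from 19, isolated by stopping step 11 before the carbonate treatment. The tertiary hydroxyl is silylated (TMSOTf, 2,6-lutidine, CH2Cl2, −78 °C) to give (2R)-2-({2-[2-(phenylsulfonyl)ethyl]-1,3-dithian-2-yl}methyl)-2-[(trimethylsilyl)oxy]henicosyl 4-methylbenzenesulfonate F1, in which epoxide formation is blocked. Deprotonation α to the sulfone (LDA, THF/DMPU, −78 → 0 °C) should then lead to intramolecular alkylation at C4, giving trimethyl{[(8S,10S)-8-nonadecyl-10-(phenylsulfonyl)-1,5-dithiaspiro[5.5]undecan-8-yl]oxy}silane F2. Desilylation with Bu4NF in THF returns to the route at 22.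

Step 6. The hindered tertiary dithianyl anion may open the hindered 2,2-disubstituted epoxide only slowly, so that the anion decays or the epoxide is deprotonated on warming. The fallback reverses the order in which the two arms are attached. It sets out from 7 and uses the unhindered parent anion 10 (from 8, as in step 5), which should open the epoxide to give (2R)-1-[(tert-butyldiphenylsilyl)oxy]-2-[(1,3-dithian-2-yl)methyl]henicosan-2-ol F3. Without protecting the tertiary hydroxyl, n-BuLi (2.2 equiv, THF/HMPA) then forms the alkoxide–dithianyl dianion, which is C-alkylated by bromide 9 (sequential Corey–Seebach bis-alkylation). This returns to the route at 13.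

Step 13. S-methylation of the hindered spiro-thioketal may be slow. During a long reaction the liberated thiol could add to enone formed by premature sulfinate loss, or the tertiary carbinol could dehydrate. The fallback avoids hydrolysing the thioketal while the β-sulfonyl ketone is exposed. It sets out from 22: oxidative transketalisation with PhI(OCOCF3)2 and ethylene glycol in MeCN at rt should give (7R,9S)-7-nonadecyl-9-(phenylsulfonyl)-1,4-dioxaspiro[4.5]decan-7-ol F4 without freeing the ketone or a thiol. Mild acetal hydrolysis (PPTS, acetone/H2O, rt) then returns to the route at 23.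

**Further compounds**

F1 | step 12 | (2R)-2-({2-[2-(phenylsulfonyl)ethyl]-1,3-dithian-2-yl}methyl)-2-[(trimethylsilyl)oxy]henicosyl 4-methylbenzenesulfonate | CCCCCCCCCCCCCCCCCCC[C@](O[Si](C)(C)C)(COS(=O)(=O)c1ccc(C)cc1)CC1(CCS(=O)(=O)c2ccccc2)SCCCS1
F2 | step 12 | trimethyl{[(8S,10S)-8-nonadecyl-10-(phenylsulfonyl)-1,5-dithiaspiro[5.5]undecan-8-yl]oxy}silane | CCCCCCCCCCCCCCCCCCC[C@]1(O[Si](C)(C)C)C[C@H](S(=O)(=O)c2ccccc2)CC2(C1)SCCCS2
F3 | step 6 | (2R)-1-[(tert-butyldiphenylsilyl)oxy]-2-[(1,3-dithian-2-yl)methyl]henicosan-2-ol | CCCCCCCCCCCCCCCCCCC[C@](O)(CO[Si](c1ccccc1)(c1ccccc1)C(C)(C)C)CC1SCCCS1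
F4 | step 13 | (7R,9S)-7-nonadecyl-9-(phenylsulfonyl)-1,4-dioxaspiro[4.5]decan-7-ol | CCCCCCCCCCCCCCCCCCC[C@]1(O)C[C@H](S(=O)(=O)c2ccccc2)CC2(C1)OCCO2
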